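**Retrosynthetic overview**

1. The dihydropyranone is the only ring that is made, and it is closed last by ring-closing metathesis of a 2-substituted acrylate ester of a homoallylic alcohol.
2. The acrylate is built on the alcohol: a phosphonoacetate ester is C-alkylated with the side-chain homoallylic iodide, then methylenated with formaldehyde.
3. The homoallylic alcohol comes from a β-formyl butanolide by reagent-controlled allylboration, which sets the pyranone C6 centre.
4. Key bond (pyranone C6 to the butanolide ring carbon): a chiral formyl-anion equivalent, formaldehyde RAMP- or SAMP-hydrazone, adds to the β-carbon of furan-2(5H)-one. Two normally electrophilic carbons are joined, the butanolide stereocentre is set, and the butanolide ring is bought.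
5. The side-chain iodide comes from dihydro-β-ionone (cyclohexene ring bought) through a terminal alkyne, zirconium-catalysed carboalumination (E-alkene) and ethylene oxide.

The hydrazone's sense of induction with furan-2(5H)-one is not assigned in advance.

**Step 1**
Reactants: 1 dihydro-β-ionone [4-(2,6,6-trimethylcyclohex-1-en-1-yl)butan-2-one]
Product: 3 2-(but-3-yn-1-yl)-1,3,3-trimethylcyclohex-1-ene, via enol phosphate 2 (not isolated)
Conditions: LiN(iPr)2 (1.1 equiv), THF, −78 °C; ClP(O)(OEt)2, −78 °C → rt; then LiN(iPr)2 (2.3 equiv), THF, −78 °C → rt; aq. NH4Cl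
Reagents that add atoms: diethyl chlorophosphate, CCOP(=O)(Cl)OCC (its atoms sit in 2 only and leave again before 3)
Why: Kinetic deprotonation on the methyl side gives the terminal enol phosphate, which is eliminated by base to the terminal alkyne (Negishi methyl ketone to alkyne conversion); the tetrasubstituted ring alkene is inert.

**Step 2**
Reactants: 3 2-(but-3-yn-1-yl)-1,3,3-trimethylcyclohex-1-ene
Product: 6 (3E)-4-methyl-6-(2,6,6-trimethylcyclohex-1-en-1-yl)hex-3-en-1-ol, via alkenylalane 4 (not isolated), via lithium aluminate 5 (not isolated)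
Conditions: Me3Al (2 equiv), Cp2ZrCl2 (0.25 equiv), ClCH2CH2Cl, rt, 12 h; volatiles stripped; n-BuLi (1 equiv), hexane/THF, 0 °C; ethylene oxide (3 equiv), 0 °C → rt; aq. HCl
Reagents that add atoms: trimethylaluminium, C[Al](C)C (the vinylic methyl); ethylene oxide, C1CO1 (CH2CH2O); n-butyllithium, [Li]CCCC (butyl and lithium sit in 5 only)
Why: Zirconium-catalysed syn-carboalumination (Negishi) puts methyl on the internal carbon and aluminium on the terminus with >98% E geometry, and the derived aluminate opens ethylene oxide with retention of that geometry.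

**Step 3**
Reactants: 6 (3E)-4-methyl-6-(2,6,6-trimethylcyclohex-1-en-1-yl)hex-3-en-1-ol
Product: 7 2-[(3E)-6-iodo-3-methylhex-3-en-1-yl]-1,3,3-trimethylcyclohex-1-ene
Conditions: iodine, PPh3, imidazole, CH2Cl2, 0 °C → rt
Reagents that add atoms: iodine, [I][I]
Why: Appel-type iodination converts the primary alcohol by SN2 displacement without touching the tri- and tetrasubstituted alkenes.

**Step 4**
Reactants: 8 RAMP or SAMP [2-(methoxymethyl)pyrrolidin-1-amine]
Product: 9 formaldehyde RAMP- or SAMP-hydrazone [2-(methoxymethyl)-N-methylidenepyrrolidin-1-amine]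
Conditions: paraformaldehyde (1.2 equiv), MgSO4, CH2Cl2, rt; distillation
Reagents that add atoms: formaldehyde (charged as paraformaldehyde), C=O
Why: Hydrazone condensation gives a monomeric, distillable aza-enamine whose azomethine carbon is nucleophilic.

**Step 5**
Reactants: 10 furan-2(5H)-one; 9 formaldehyde RAMP- or SAMP-hydrazone (1.5 equiv; the enantiomer that furnishes the (4S)-adduct)
Product: 12 (4S)-4-[(E)-{[2-(methoxymethyl)pyrrolidin-1-yl]imino}methyl]oxolan-2-one, via silyl ketene acetal 11 (not isolated)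
Conditions: TBSOTf (1.2 equiv), CH2Cl2, −78 °C → −40 °C; then pH 7 sodium phosphate buffer, rt
Reagents that add atoms: tert-butyldimethylsilyl triflate, CC(C)(C)[Si](C)(C)OS(=O)(=O)C(F)(F)F (the silyl group sits in 11 only)
Why: Silyl-triflate-promoted aza-enamine Michael addition: the neutral hydrazone acts as a chiral formyl-anion equivalent and attacks the β-carbon of the O-silylated butenolide, with the methoxymethylpyrrolidine auxiliary shielding one face so that the ring stereocentre (the (R)-butanolide centre of the target) is set; buffer hydrolysis of the ketene acetal returns the lactone.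

**Step 6**
Reactants: 12 (4S)-4-[(E)-{[2-(methoxymethyl)pyrrolidin-1-yl]imino}methyl]oxolan-2-one
Product: 14 (4R)-4-[(1R)-1-hydroxybut-3-en-1-yl]oxolan-2-one, via aldehyde 13 (not isolated)
Conditions: O3, CH2Cl2, −78 °C; Ar purge; then (+)-Ipc2B(allyl) (from (−)-α-pinene, 1.5 equiv, pentane solution), Et2O, −78 °C, 2 h; then pH 7 buffer, 30% H2O2, MeOH, 0 °C
Reagents that add atoms: ozone, [O-][O+]=O (the carbinol oxygen); (+)-B-allyldiisopinocampheylborane, C=CCB([C@H]1C[C@H]2C[C@@H]([C@@H]1C)C2(C)C)[C@H]1C[C@H]2C[C@@H]([C@@H]1C)C2(C)C (the allyl group)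
Why: Ozonolytic hydrazone cleavage at −78 °C frees the epimerisable β-formyl lactone without racemisation, and Brown allylboration through a closed chair transition state adds allyl to the Re face under reagent control (the α-centre carries two near-equal CH2 arms and exerts little bias), setting the (R)-carbinol; the lactone does not react with the allylborane at −78 °C.

**Step 7**
Reactants: 14 (4R)-4-[(1R)-1-hydroxybut-3-en-1-yl]oxolan-2-one; 15 (diethoxyphosphoryl)acetic acid (1.3 equiv)
Product: 16 (1R)-1-[(3R)-5-oxooxolan-3-yl]but-3-en-1-yl 2-(diethoxyphosphoryl)acetate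
Conditions: N,N'-diisopropylcarbodiimide (1.5 equiv), DMAP (0.1 equiv), CH2Cl2, 0 °C → rt
Reagents that add atoms: none
Why: Steglich-type carbodiimide/DMAP esterification of the secondary alcohol under near-neutral conditions that avoid lactone migration; no stereocentre is touched.

**Step 8**
Reactants: 16 (1R)-1-[(3R)-5-oxooxolan-3-yl]but-3-en-1-yl 2-(diethoxyphosphoryl)acetate; 7 2-[(3E)-6-iodo-3-methylhex-3-en-1-yl]-1,3,3-trimethylcyclohex-1-ene (1.2 equiv)
Product: 18 (1R)-1-[(3R)-5-oxooxolan-3-yl]but-3-en-1-yl (5E)-6-methyl-2-methylidene-8-(2,6,6-trimethylcyclohex-1-en-1-yl)oct-5-enoate, via alkylated phosphonate 17 (not isolated)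
Conditions: NaH (1.0 equiv), THF, 0 °C → rt; 7, DMF, 50 °C; then K2CO3 (3 equiv), paraformaldehyde (5 equiv), 60 °C
Reagents that add atoms: formaldehyde (charged as paraformaldehyde), C=O (the methylidene carbon)
Why: The phosphonoacetate proton (pKa about 19) is removed selectively beside the lactone α-protons (about 25), the stabilised carbanion is C-alkylated by the primary iodide (SN2), and Horner–Wadsworth–Emmons reaction with formaldehyde installs the 1,1-disubstituted acrylate.

**Step 9**
Reactants: 18 (1R)-1-[(3R)-5-oxooxolan-3-yl]but-3-en-1-yl (5E)-6-methyl-2-methylidene-8-(2,6,6-trimethylcyclohex-1-en-1-yl)oct-5-enoate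
Product: 19 (6R)-3-[(3E)-4-methyl-6-(2,6,6-trimethylcyclohex-1-en-1-yl)hex-3-en-1-yl]-6-[(3R)-5-oxooxolan-3-yl]-5,6-dihydro-2H-pyran-2-one (CNP0207009.2)
Conditions: second-generation Grubbs catalyst RuCl2(=CHPh)(PCy3)(H2IMes) (5–10 mol %), 1,4-benzoquinone (10 mol %), toluene (5 mM), 80 °C
Reagents that add atoms: none
Why: Ring-closing metathesis of the monosubstituted alkene with the 2-substituted acrylate gives the trisubstituted endocyclic enoate of the six-membered lactone with loss of ethene; the hindered side-chain alkenes cannot compete (only four- or nine-membered rings would result) and both stereocentres are untouched.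

**Compound list**

1 | dihydro-β-ionone, 4-(2,6,6-trimethylcyclohex-1-en-1-yl)butan-2-one | CC(=O)CCC1=C(C)CCCC1(C)C | starting material
2 | diethyl 4-(2,6,6-trimethylcyclohex-1-en-1-yl)but-1-en-2-yl phosphate (enol phosphate) | C=C(CCC1=C(C)CCCC1(C)C)OP(=O)(OCC)OCC | intermediate
3 | 2-(but-3-yn-1-yl)-1,3,3-trimethylcyclohex-1-ene | C#CCCC1=C(C)CCCC1(C)C | intermediate
4 | dimethyl[(1E)-2-methyl-4-(2,6,6-trimethylcyclohex-1-en-1-yl)but-1-en-1-yl]alumane (alkenylalane) | C[Al](C)/C=C(\C)CCC1=C(C)CCCC1(C)C | intermediate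
5 | lithium butyl(dimethyl)[(1E)-2-methyl-4-(2,6,6-trimethylcyclohex-1-en-1-yl)but-1-en-1-yl]aluminate | [Li+].CCCC[Al-](C)(C)/C=C(\C)CCC1=C(C)CCCC1(C)C | intermediate
6 | (3E)-4-methyl-6-(2,6,6-trimethylcyclohex-1-en-1-yl)hex-3-en-1-ol | OCC/C=C(\C)CCC1=C(C)CCCC1(C)C | intermediate
7 | 2-[(3E)-6-iodo-3-methylhex-3-en-1-yl]-1,3,3-trimethylcyclohex-1-ene | ICC/C=C(\C)CCC1=C(C)CCCC1(C)C | intermediate
8 | RAMP or SAMP, 2-(methoxymethyl)pyrrolidin-1-amine (auxiliary drawn without its configuration throughout) | COCC1CCCN1N | starting material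
9 | formaldehyde RAMP- or SAMP-hydrazone, 2-(methoxymethyl)-N-methylidenepyrrolidin-1-amine | COCC1CCCN1N=C | intermediate
10 | furan-2(5H)-one | O=C1OCC=C1 | starting material
11 | tert-butyl{[(4S)-4-[(E)-{[2-(methoxymethyl)pyrrolidin-1-yl]imino}methyl]-4,5-dihydrofuran-2-yl]oxy}dimethylsilane (silyl ketene acetal) | COCC1CCCN1/N=C/[C@H]1COC(O[Si](C)(C)C(C)(C)C)=C1 | intermediate
12 | (4S)-4-[(E)-{[2-(methoxymethyl)pyrrolidin-1-yl]imino}methyl]oxolan-2-one | COCC1CCCN1/N=C/[C@H]1COC(=O)C1 | intermediate
13 | (3R)-5-oxooxolane-3-carbaldehyde | O=C[C@H]1COC(=O)C1 | intermediate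
14 | (4R)-4-[(1R)-1-hydroxybut-3-en-1-yl]oxolan-2-one | C=CC[C@H]([C@H]1COC(=O)C1)O | intermediate
15 | (diethoxyphosphoryl)acetic acid | OC(=O)CP(=O)(OCC)OCC | starting material
16 | (1R)-1-[(3R)-5-oxooxolan-3-yl]but-3-en-1-yl 2-(diethoxyphosphoryl)acetate | C=CC[C@H]([C@H]1COC(=O)C1)OC(=O)CP(=O)(OCC)OCC | intermediate
17 | (1R)-1-[(3R)-5-oxooxolan-3-yl]but-3-en-1-yl (5E)-2-(diethoxyphosphoryl)-6-methyl-8-(2,6,6-trimethylcyclohex-1-en-1-yl)oct-5-enoate (both epimers at C2) | C=CC[C@H]([C@H]1COC(=O)C1)OC(=O)C(CC/C=C(\C)CCC1=C(C)CCCC1(C)C)P(=O)(OCC)OCC | intermediate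
18 | (1R)-1-[(3R)-5-oxooxolan-3-yl]but-3-en-1-yl (5E)-6-methyl-2-methylidene-8-(2,6,6-trimethylcyclohex-1-en-1-yl)oct-5-enoate | C=CC[C@H]([C@H]1COC(=O)C1)OC(=O)C(=C)CC/C=C(\C)CCC1=C(C)CCCC1(C)C | intermediate
19 | (6R)-3-[(3E)-4-methyl-6-(2,6,6-trimethylcyclohex-1-en-1-yl)hex-3-en-1-yl]-6-[(3R)-5-oxooxolan-3-yl]-5,6-dihydro-2H-pyran-2-one | CC1=C(CC/C(C)=C/CCC2=CC[C@H]([C@H]3COC(=O)C3)OC2=O)C(C)(C)CCC1 | target

**Step count and risks**

Total steps: 9. Longest linear sequence: 6 (steps 4 to 9); the side-chain branch (steps 1 to 3) joins at step 8.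

Steps most likely to fail:

Step 5. Furan-2(5H)-one is a weak acceptor, and the level of auxiliary induction is the least certain point of the route. The fallback sets out from 10 and comes back at 13. Conjugate addition of K[CH2=CHBF3] to 10 with Rh(acac)(C2H4)2 and (S)-BINAP in dioxane/H2O gives (4S)-4-ethenyloxolan-2-one F1. (S)-BINAP is the enantiomer that gives (S)-3-phenylcyclohexanone from cyclohex-2-enone, and the same facial mode gives the (4S)-lactone. Ozonolysis of F1 (O3, CH2Cl2, −78 °C; Me2S) cleaves the vinyl group to 13, whose solution goes straight into the allylboration of step 6. The stereocentre is then set by a catalyst and a latent formyl group instead of the auxiliary.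

Step 6. Aldehyde 13 is epimerisable, the allylation may be mismatched, and the free alcohol 14 can undergo lactone migration. The fallback sets out from 13 and comes back at 16. Barbier allylation of the solution of 13 with allyl bromide and indium powder in THF/H2O (no base) gives 14 together with its carbinol epimer (4R)-4-[(1S)-1-hydroxybut-3-en-1-yl]oxolan-2-one F2, and the two are separated on silica. 14 goes on through step 7. F2 is esterified with 15 under Mitsunobu conditions (PPh3, DIAD, THF, 0 °C), which inverts the carbinol centre and gives the same ester 16, so both epimers are used.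

Step 8. The unactivated homoallylic iodide may alkylate slowly or eliminate to the diene, and the base and formaldehyde act on a bis-ester. The fallback sets out from 7 and comes back at 18. Alkylation of the sodium salt of triethyl phosphonoacetate with 7 (NaH, DMF, 50 °C) gives ethyl (5E)-2-(diethoxyphosphoryl)-6-methyl-8-(2,6,6-trimethylcyclohex-1-en-1-yl)oct-5-enoate F3. Methylenation (K2CO3, aqueous formaldehyde) gives ethyl (5E)-6-methyl-2-methylidene-8-(2,6,6-trimethylcyclohex-1-en-1-yl)oct-5-enoate F4. Saponification (LiOH, THF/H2O) gives (5E)-6-methyl-2-methylidene-8-(2,6,6-trimethylcyclohex-1-en-1-yl)oct-5-enoic acid F5. Carbodiimide/DMAP esterification of 14 with F5 then gives 18 directly, so all strongly basic operations are done on a simple ester.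

**Further compounds**

F1 | step 5 | (4S)-4-ethenyloxolan-2-one | C=C[C@H]1COC(=O)C1
F2 | step 6 | (4R)-4-[(1S)-1-hydroxybut-3-en-1-yl]oxolan-2-one | C=CC[C@@H]([C@H]1COC(=O)C1)O
F3 | step 8 | ethyl (5E)-2-(diethoxyphosphoryl)-6-methyl-8-(2,6,6-trimethylcyclohex-1-en-1-yl)oct-5-enoate | CCOC(=O)C(CC/C=C(\C)CCC1=C(C)CCCC1(C)C)P(=O)(OCC)OCC
F4 | step 8 | ethyl (5E)-6-methyl-2-methylidene-8-(2,6,6-trimethylcyclohex-1-en-1-yl)oct-5-enoate | CCOC(=O)C(=C)CC/C=C(\C)CCC1=C(C)CCCC1(C)C
F5 | step 8 | (5E)-6-methyl-2-methylidene-8-(2,6,6-trimethylcyclohex-1-en-1-yl)oct-5-enoic acid | OC(=O)C(=C)CC/C=C(\C)CCC1=C(C)CCCC1(C)C
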